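**Retrosynthetic overview**

1. Rings are lettered A to F along the chain (A = 2,4,6-trihydroxyphenyl end, F = 3,4,5-trihydroxyphenyl end); ring C is numbered C1 (O to ring B), C2 (H), C3 to C5 (OH), C6 (O to ring D). Target 33 comes from its pentadecamethyl ether 32 by BBr3, and 32 is cut at the C6–O–ring D ether into phenol 21 (rings A–C) and boronic acid 31 (rings D–F).
2. The strategy rests on ring C, which has five contiguous oxygenated carbons and one CH. C3, C4, C5 and C6 are the four carbons of dimethyl squarate 13; C1 and C2 are the two carbons of a 1-aryloxyvinyl group that already carries the hindered oxygen of ring B. Ring C is closed through the C2–C3 bond in the thermal rearrangement of cyclobutenone 16 to phenol 19.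
3. The carbinol oxygen (future C6–O) is silylated in the flask in which 16 is made, so the two para oxygens of ring C leave the key step differentiated and the product cannot oxidise to a quinone. The free C3–OH is then methylated and the silyl group removed to free C6–OH for arylation.
4. Rings A, B, D, E and F are bought benzene rings joined by copper-mediated diaryl ether couplings (A–B by Ullmann coupling and Dakin oxidation, D–E–F by two Chan–Lam couplings). The two vinyl carbons come from trichloroethylene via ethynyl ether 11 and 1-stannylvinyl ether 12. Ring C is the only ring formed, after the A–B unit is in place and before the union with D–F.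

Key step: step 8

Remark: the target has no stereocentre; the one stereocentre on the route (C4 of cyclobutenone 16) is racemic and disappears in step 8. Compounds 4, 22 and 23 are taken as purchasable building blocks.

**Route**

Step 1
Reactants: 1 2,4,6-trimethoxybenzaldehyde
Product: 3 2,4,6-trimethoxyphenol, via aryl formate 2 (not isolated)
Conditions: 30% aq. H2O2, cat. H2SO4, MeOH, 0 °C to rt
Reagents that add atoms: hydrogen peroxide, OO
Why: Acid-catalysed Dakin (Baeyer–Villiger-type) oxidation, in which the very electron-rich aryl group migrates from carbon to oxygen in the peroxide adduct and the aryl formate is methanolysed in the same flask.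

Step 2
Reactants: 3 2,4,6-trimethoxyphenol; 4 4-bromo-2,6-dimethoxybenzaldehyde
Product: 5 2,6-dimethoxy-4-(2,4,6-trimethoxyphenoxy)benzaldehyde
Conditions: CuI (10 mol %), picolinic acid (20 mol %), K3PO4, DMSO, 90 °C, argon
Reagents that add atoms: none
Why: Ligand-accelerated Ullmann diaryl ether coupling, suited to phenols with two ortho substituents, with an aryl bromide that is unhindered at the reacting carbon and activated by its para formyl group.

Step 3
Reactants: 5 2,6-dimethoxy-4-(2,4,6-trimethoxyphenoxy)benzaldehyde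
Product: 7 2,6-dimethoxy-4-(2,4,6-trimethoxyphenoxy)phenol, via aryl formate 6 (not isolated)
Conditions: 30% aq. H2O2, cat. H2SO4, MeOH, 0 °C to rt
Reagents that add atoms: hydrogen peroxide, OO
Why: Dakin oxidation again, favoured by the two ortho methoxy groups and the para aryloxy group on the migrating ring, which should give the hindered ring B phenol without a protecting group.

Step 4
Reactants: 7 2,6-dimethoxy-4-(2,4,6-trimethoxyphenoxy)phenol
Product: 8 2-{[(E)-1,2-dichloroethenyl]oxy}-1,3-dimethoxy-5-(2,4,6-trimethoxyphenoxy)benzene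
Conditions: trichloroethylene, K2CO3, DMF, 70 °C, N2
Reagents that add atoms: trichloroethylene, ClC=C(Cl)Cl
Why: Known dichlorovinyl ether synthesis, in which base turns trichloroethylene into dichloroacetylene and the phenoxide adds to it in anti fashion, which sets the E geometry.

Step 5
Reactants: 8 2-{[(E)-1,2-dichloroethenyl]oxy}-1,3-dimethoxy-5-(2,4,6-trimethoxyphenoxy)benzene
Product: 11 2-(ethynyloxy)-1,3-dimethoxy-5-(2,4,6-trimethoxyphenoxy)benzene, via chloroalkyne 9 (not isolated), via lithium acetylide 10 (not isolated)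
Conditions: n-BuLi (2.5 equiv), THF, −78 to −40 °C; then H2O, −78 °C to rt
Reagents that add atoms: none
Why: Greene-type ynol ether synthesis, in which n-BuLi removes HCl, chlorine–lithium exchange on the chloroalkyne gives the lithium acetylide and water protonates it, all at temperatures where the ring C–H bonds between two methoxy groups should not be metalated.

Step 6
Reactants: 11 2-(ethynyloxy)-1,3-dimethoxy-5-(2,4,6-trimethoxyphenoxy)benzene
Product: 12 tributyl{1-[2,6-dimethoxy-4-(2,4,6-trimethoxyphenoxy)phenoxy]ethenyl}stannane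
Conditions: Bu3SnH (slow addition), Pd(PPh3)4 (2 mol %), THF, 0 °C to rt; Et3N-deactivated silica
Reagents that add atoms: tributyltin hydride, CCCC[SnH](CCCC)CCCC
Why: Palladium-catalysed syn hydrostannylation of an alkynyl ether, which places tin on the oxygen-bearing carbon as is usual for 1-alkoxyalkynes, and a terminal alkyne leaves no alkene geometry to control.

Step 7
Reactants: 12 tributyl{1-[2,6-dimethoxy-4-(2,4,6-trimethoxyphenoxy)phenoxy]ethenyl}stannane; 13 dimethyl squarate
Product: 16 racemic 4-[(tert-butyldimethylsilyl)oxy]-4-{1-[2,6-dimethoxy-4-(2,4,6-trimethoxyphenoxy)phenoxy]ethenyl}-2,3-dimethoxycyclobut-2-en-1-one, via vinyllithium 14 (not isolated), via lithium alkoxide 15 (not isolated)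
Conditions: n-BuLi, THF, −78 °C; cannulate into 13, THF, −78 °C; TBSOTf, −78 to −20 °C
Reagents that add atoms: tert-butyldimethylsilyl trifluoromethanesulfonate, CC(C)(C)[Si](C)(C)OS(=O)(=O)C(F)(F)F
Why: Tin–lithium exchange is fast and site-specific at −78 °C, the 1-aryloxyvinyllithium adds 1,2 to one of the two equivalent carbonyl groups of the squarate, and the lithium alkoxide is O-silylated in the same flask; the new carbinol stereocentre forms without control (racemic) and is lost in step 8.

Step 8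
Reactants: 16 racemic 4-[(tert-butyldimethylsilyl)oxy]-4-{1-[2,6-dimethoxy-4-(2,4,6-trimethoxyphenoxy)phenoxy]ethenyl}-2,3-dimethoxycyclobut-2-en-1-one
Product: 19 4-[(tert-butyldimethylsilyl)oxy]-5-[2,6-dimethoxy-4-(2,4,6-trimethoxyphenoxy)phenoxy]-2,3-dimethoxyphenol, via vinylketene 17 (not isolated), via cyclohexadienone 18 (not isolated)
Conditions: degassed toluene (0.02 M), 110 °C, argon
Reagents that add atoms: none
Why: Heating should open the cyclobutenone by conrotatory four-electron cleavage of its C1–C4 bond to vinylketene 17, in which the ketene carbon and the CH2 terminus of the 1-aryloxyvinyl group are the two ends of a cis-dienylketene; a thermal six-electron electrocyclisation joins them (the one new C–C bond, C3–C2 of ring C) to give cyclohexa-2,4-dienone 18, and a proton shift from its CH2 group aromatises it to phenol 19. The closest known reaction type is the Moore rearrangement of squarate-derived 4-alkenyl-4-hydroxy- and 4-siloxycyclobutenones to hydroquinones and their mono-ethers. Ring C is closed as a six-membered carbocycle by disrotatory 6π electrocyclisation, and no stereocentre is formed, since the racemic carbinol carbon becomes an sp2 ring carbon. The selectivity needed is torquoselectivity: the vinyl group has to turn inward, and the silyloxy group, a strong donor, prefers outward rotation, which leaves the vinyl group on the ketene side. No regiochemical question arises, because only the C1–C4 bond can open and the squarate was symmetric before the addition. The silyl group sits para to the new hydroxyl and cannot migrate, so the two oxygens of the hydroquinone leave the step told apart and the product is protected against oxidation to the quinone.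

Step 9
Reactants: 19 4-[(tert-butyldimethylsilyl)oxy]-5-[2,6-dimethoxy-4-(2,4,6-trimethoxyphenoxy)phenoxy]-2,3-dimethoxyphenol
Product: 20 tert-butyl{6-[2,6-dimethoxy-4-(2,4,6-trimethoxyphenoxy)phenoxy]-2,3,4-trimethoxyphenoxy}dimethylsilane
Conditions: MeI, K2CO3, acetone, 40 °C
Reagents that add atoms: iodomethane, CI
Why: Williamson methylation of the only free hydroxyl, while the aryl silyl ether, shielded by two ortho substituents, should survive dry carbonate in acetone.

Step 10
Reactants: 20 tert-butyl{6-[2,6-dimethoxy-4-(2,4,6-trimethoxyphenoxy)phenoxy]-2,3,4-trimethoxyphenoxy}dimethylsilane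
Product: 21 6-[2,6-dimethoxy-4-(2,4,6-trimethoxyphenoxy)phenoxy]-2,3,4-trimethoxyphenol
Conditions: Bu4NF, AcOH, THF, 0 °C to rt
Reagents that add atoms: none
Why: Fluoride desilylation of an aryl silyl ether, buffered with acetic acid so that the electron-rich phenoxide is not left exposed to air.

Step 11
Reactants: 22 3,4,5-trimethoxyphenylboronic acid; 23 4-bromo-2,6-dimethoxyphenol
Product: 24 5-bromo-1,3-dimethoxy-2-(3,4,5-trimethoxyphenoxy)benzene
Conditions: Cu(OAc)2 (2 equiv), pyridine, 4 Å MS, CH2Cl2, dry air, rt; 22 in excess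
Reagents that add atoms: none
Why: Chan–Lam–Evans coupling, in which the unhindered arylboronic acid transmetalates to the divalent copper phenoxide and C–O reductive elimination follows at room temperature, conditions under which the aryl bromide is inert and the sieves keep the boronic acid from turning into its phenol.

Step 12
Reactants: 24 5-bromo-1,3-dimethoxy-2-(3,4,5-trimethoxyphenoxy)benzene
Product: 27 [3,5-dimethoxy-4-(3,4,5-trimethoxyphenoxy)phenyl]boronic acid, via aryllithium 25 (not isolated), via lithium borate 26 (not isolated)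
Conditions: B(OiPr)3, n-BuLi, THF, −78 °C; then 1 M HCl, rt
Reagents that add atoms: triisopropyl borate, CC(C)OB(OC(C)C)OC(C)C; water, O
Why: Bromine–lithium exchange with in-flask trapping by the borate, faster at −78 °C than any ortho-lithiation of the methoxyarenes, followed by acid hydrolysis of the borate to the boronic acid.

Step 13
Reactants: 27 [3,5-dimethoxy-4-(3,4,5-trimethoxyphenoxy)phenyl]boronic acid; 23 4-bromo-2,6-dimethoxyphenol
Product: 28 5-bromo-2-[3,5-dimethoxy-4-(3,4,5-trimethoxyphenoxy)phenoxy]-1,3-dimethoxybenzene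
Conditions: Cu(OAc)2 (2 equiv), pyridine, 4 Å MS, CH2Cl2, dry air, rt; 27 in slight excess
Reagents that add atoms: none
Why: Second Chan–Lam–Evans coupling of the same hindered bromophenol with an unhindered boronic acid, which adds ring D and keeps the bromide as the handle for the next borylation.

Step 14
Reactants: 28 5-bromo-2-[3,5-dimethoxy-4-(3,4,5-trimethoxyphenoxy)phenoxy]-1,3-dimethoxybenzene
Product: 31 {4-[3,5-dimethoxy-4-(3,4,5-trimethoxyphenoxy)phenoxy]-3,5-dimethoxyphenyl}boronic acid, via aryllithium 29 (not isolated), via lithium borate 30 (not isolated)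
Conditions: B(OiPr)3, n-BuLi, THF, −78 °C; then 1 M HCl, rt
Reagents that add atoms: triisopropyl borate, CC(C)OB(OC(C)C)OC(C)C; water, O
Why: Bromine–lithium exchange, borylation and hydrolysis as in step 12, on a substrate with the same substitution pattern around the C–Br bond.

Step 15
Reactants: 21 6-[2,6-dimethoxy-4-(2,4,6-trimethoxyphenoxy)phenoxy]-2,3,4-trimethoxyphenol; 31 {4-[3,5-dimethoxy-4-(3,4,5-trimethoxyphenoxy)phenoxy]-3,5-dimethoxyphenyl}boronic acid
Product: 32 2-{4-[3,5-dimethoxy-4-(3,4,5-trimethoxyphenoxy)phenoxy]-3,5-dimethoxyphenoxy}-1-[2,6-dimethoxy-4-(2,4,6-trimethoxyphenoxy)phenoxy]-3,4,5-trimethoxybenzene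
Conditions: Cu(OAc)2 (2 equiv), pyridine, 4 Å MS, CH2Cl2, dry air, rt; 31 (2 equiv) added in portions
Reagents that add atoms: none
Why: Chan–Lam–Evans coupling of the single free hydroxyl of ring C (C6–OH) with a boronic acid that is unhindered at boron, under room-temperature conditions that the fourteen methyl ethers and the diaryl ethers should tolerate.

Step 16
Reactants: 32 2-{4-[3,5-dimethoxy-4-(3,4,5-trimethoxyphenoxy)phenoxy]-3,5-dimethoxyphenoxy}-1-[2,6-dimethoxy-4-(2,4,6-trimethoxyphenoxy)phenoxy]-3,4,5-trimethoxybenzene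
Product: 33 4-{3,5-dihydroxy-4-[3,5-dihydroxy-4-(3,4,5-trihydroxyphenoxy)phenoxy]phenoxy}-5-[2,6-dihydroxy-4-(2,4,6-trihydroxyphenoxy)phenoxy]benzene-1,2,3-triol (CNP0270681.0)
Conditions: BBr3 (large excess), CH2Cl2, −78 °C to rt, argon; then H2O, 0 °C
Reagents that add atoms: none
Why: Lewis acid-mediated ether cleavage, in which BBr3 complexes each methoxy oxygen and bromide removes the methyl group by SN2 attack, while the diaryl ether C–O bonds offer no alkyl carbon and should stay intact.

**Compound list**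

1 | 2,4,6-trimethoxybenzaldehyde | COc1cc(OC)c(C=O)c(OC)c1 | starting material
2 | 2,4,6-trimethoxyphenyl formate | COc1cc(OC)c(OC=O)c(OC)c1 | intermediate
3 | 2,4,6-trimethoxyphenol | COc1cc(OC)c(O)c(OC)c1 | intermediate
4 | 4-bromo-2,6-dimethoxybenzaldehyde | COc1cc(Br)cc(OC)c1C=O | starting material
5 | 2,6-dimethoxy-4-(2,4,6-trimethoxyphenoxy)benzaldehyde | COc1cc(Oc2c(OC)cc(OC)cc2OC)cc(OC)c1C=O | intermediate
6 | 2,6-dimethoxy-4-(2,4,6-trimethoxyphenoxy)phenyl formate | COc1cc(Oc2c(OC)cc(OC)cc2OC)cc(OC)c1OC=O | intermediate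
7 | 2,6-dimethoxy-4-(2,4,6-trimethoxyphenoxy)phenol | COc1cc(Oc2c(OC)cc(OC)cc2OC)cc(OC)c1O | intermediate
8 | 2-{[(E)-1,2-dichloroethenyl]oxy}-1,3-dimethoxy-5-(2,4,6-trimethoxyphenoxy)benzene | COc1cc(Oc2c(OC)cc(OC)cc2OC)cc(OC)c1O/C(Cl)=C\Cl | intermediate
9 | 2-[(chloroethynyl)oxy]-1,3-dimethoxy-5-(2,4,6-trimethoxyphenoxy)benzene | COc1cc(Oc2c(OC)cc(OC)cc2OC)cc(OC)c1OC#CCl | intermediate
10 | lithium {[2,6-dimethoxy-4-(2,4,6-trimethoxyphenoxy)phenoxy]ethynide} | COc1cc(Oc2c(OC)cc(OC)cc2OC)cc(OC)c1OC#C[Li] | intermediate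
11 | 2-(ethynyloxy)-1,3-dimethoxy-5-(2,4,6-trimethoxyphenoxy)benzene | COc1cc(Oc2c(OC)cc(OC)cc2OC)cc(OC)c1OC#C | intermediate
12 | tributyl{1-[2,6-dimethoxy-4-(2,4,6-trimethoxyphenoxy)phenoxy]ethenyl}stannane | CCCC[Sn](CCCC)(CCCC)C(=C)Oc1c(OC)cc(Oc2c(OC)cc(OC)cc2OC)cc1OC | intermediate
13 | dimethyl squarate (3,4-dimethoxycyclobut-3-ene-1,2-dione) | COC1=C(OC)C(=O)C1=O | starting material
14 | {1-[2,6-dimethoxy-4-(2,4,6-trimethoxyphenoxy)phenoxy]ethenyl}lithium | [Li]C(=C)Oc1c(OC)cc(Oc2c(OC)cc(OC)cc2OC)cc1OC | intermediate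
15 | lithium alkoxide of racemic 4-hydroxy-2,3-dimethoxy-4-{1-[2,6-dimethoxy-4-(2,4,6-trimethoxyphenoxy)phenoxy]ethenyl}cyclobut-2-en-1-one | COC1=C(OC)C([O-])(C(=C)Oc2c(OC)cc(Oc3c(OC)cc(OC)cc3OC)cc2OC)C1=O.[Li+] | intermediate
16 | racemic 4-[(tert-butyldimethylsilyl)oxy]-4-{1-[2,6-dimethoxy-4-(2,4,6-trimethoxyphenoxy)phenoxy]ethenyl}-2,3-dimethoxycyclobut-2-en-1-one | COC1=C(OC)C(O[Si](C)(C)C(C)(C)C)(C(=C)Oc2c(OC)cc(Oc3c(OC)cc(OC)cc3OC)cc2OC)C1=O | intermediate
17 | (Z)-4-[(tert-butyldimethylsilyl)oxy]-5-[2,6-dimethoxy-4-(2,4,6-trimethoxyphenoxy)phenoxy]-2,3-dimethoxyhexa-1,3,5-trien-1-one (vinylketene) | COC(=C=O)/C(OC)=C(/O[Si](C)(C)C(C)(C)C)C(=C)Oc1c(OC)cc(Oc2c(OC)cc(OC)cc2OC)cc1OC | intermediate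
18 | 4-[(tert-butyldimethylsilyl)oxy]-5-[2,6-dimethoxy-4-(2,4,6-trimethoxyphenoxy)phenoxy]-2,3-dimethoxycyclohexa-2,4-dien-1-one | COC1=C(OC)C(O[Si](C)(C)C(C)(C)C)=C(Oc2c(OC)cc(Oc3c(OC)cc(OC)cc3OC)cc2OC)CC1=O | intermediate
19 | 4-[(tert-butyldimethylsilyl)oxy]-5-[2,6-dimethoxy-4-(2,4,6-trimethoxyphenoxy)phenoxy]-2,3-dimethoxyphenol | COc1c(O)cc(Oc2c(OC)cc(Oc3c(OC)cc(OC)cc3OC)cc2OC)c(O[Si](C)(C)C(C)(C)C)c1OC | intermediate
20 | tert-butyl{6-[2,6-dimethoxy-4-(2,4,6-trimethoxyphenoxy)phenoxy]-2,3,4-trimethoxyphenoxy}dimethylsilane | COc1cc(Oc2c(OC)cc(Oc3c(OC)cc(OC)cc3OC)cc2OC)c(O[Si](C)(C)C(C)(C)C)c(OC)c1OC | intermediate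
21 | 6-[2,6-dimethoxy-4-(2,4,6-trimethoxyphenoxy)phenoxy]-2,3,4-trimethoxyphenol | COc1cc(Oc2c(OC)cc(Oc3c(OC)cc(OC)cc3OC)cc2OC)c(O)c(OC)c1OC | intermediate
22 | 3,4,5-trimethoxyphenylboronic acid | COc1cc(B(O)O)cc(OC)c1OC | starting material
23 | 4-bromo-2,6-dimethoxyphenol | COc1cc(Br)cc(OC)c1O | starting material
24 | 5-bromo-1,3-dimethoxy-2-(3,4,5-trimethoxyphenoxy)benzene | COc1cc(Br)cc(OC)c1Oc1cc(OC)c(OC)c(OC)c1 | intermediate
25 | [3,5-dimethoxy-4-(3,4,5-trimethoxyphenoxy)phenyl]lithium | [Li]c1cc(OC)c(Oc2cc(OC)c(OC)c(OC)c2)c(OC)c1 | intermediate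
26 | lithium [3,5-dimethoxy-4-(3,4,5-trimethoxyphenoxy)phenyl]tri(propan-2-yloxy)borate | CC(C)O[B-](OC(C)C)(OC(C)C)c1cc(OC)c(Oc2cc(OC)c(OC)c(OC)c2)c(OC)c1.[Li+] | intermediate
27 | [3,5-dimethoxy-4-(3,4,5-trimethoxyphenoxy)phenyl]boronic acid | COc1cc(B(O)O)cc(OC)c1Oc1cc(OC)c(OC)c(OC)c1 | intermediate
28 | 5-bromo-2-[3,5-dimethoxy-4-(3,4,5-trimethoxyphenoxy)phenoxy]-1,3-dimethoxybenzene | COc1cc(Br)cc(OC)c1Oc1cc(OC)c(Oc2cc(OC)c(OC)c(OC)c2)c(OC)c1 | intermediate
29 | {4-[3,5-dimethoxy-4-(3,4,5-trimethoxyphenoxy)phenoxy]-3,5-dimethoxyphenyl}lithium | [Li]c1cc(OC)c(Oc2cc(OC)c(Oc3cc(OC)c(OC)c(OC)c3)c(OC)c2)c(OC)c1 | intermediate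
30 | lithium {4-[3,5-dimethoxy-4-(3,4,5-trimethoxyphenoxy)phenoxy]-3,5-dimethoxyphenyl}tri(propan-2-yloxy)borate | CC(C)O[B-](OC(C)C)(OC(C)C)c1cc(OC)c(Oc2cc(OC)c(Oc3cc(OC)c(OC)c(OC)c3)c(OC)c2)c(OC)c1.[Li+] | intermediate
31 | {4-[3,5-dimethoxy-4-(3,4,5-trimethoxyphenoxy)phenoxy]-3,5-dimethoxyphenyl}boronic acid | COc1cc(B(O)O)cc(OC)c1Oc1cc(OC)c(Oc2cc(OC)c(OC)c(OC)c2)c(OC)c1 | intermediate
32 | 2-{4-[3,5-dimethoxy-4-(3,4,5-trimethoxyphenoxy)phenoxy]-3,5-dimethoxyphenoxy}-1-[2,6-dimethoxy-4-(2,4,6-trimethoxyphenoxy)phenoxy]-3,4,5-trimethoxybenzene (pentadecamethyl ether of 33) | COc1cc(OC)c(Oc2cc(OC)c(Oc3cc(OC)c(OC)c(OC)c3Oc3cc(OC)c(Oc4cc(OC)c(Oc5cc(OC)c(OC)c(OC)c5)c(OC)c4)c(OC)c3)c(OC)c2)c(OC)c1 | intermediate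
33 | 4-{3,5-dihydroxy-4-[3,5-dihydroxy-4-(3,4,5-trihydroxyphenoxy)phenoxy]phenoxy}-5-[2,6-dihydroxy-4-(2,4,6-trihydroxyphenoxy)phenoxy]benzene-1,2,3-triol (CNP0270681.0) | Oc1cc(O)c(Oc2cc(O)c(Oc3cc(O)c(O)c(O)c3Oc3cc(O)c(Oc4cc(O)c(Oc5cc(O)c(O)c(O)c5)c(O)c4)c(O)c3)c(O)c2)c(O)c1 | target

**Step count and risks**

Total step count: 16. Longest linear sequence: 12 steps (steps 1 to 10, then 15 and 16); the ring D–F branch (steps 11 to 14) joins at step 15.

Steps most likely to fail:

1. Step 8 (key step). The vinylketene may be diverted before the crowded aryloxyvinyl terminus closes onto it: by dimerisation, by reversal of the ring opening followed by inward rotation of the silyloxy group, or by loss of the silyl group at 110 °C. The fallback gives up the ring construction and brings ring C in as a bought, fully oxygenated benzene ring; it sets out from phenol 7 and comes back at phenol 21. Commercial 2,3,4-trimethoxybenzaldehyde would be taken by Dakin oxidation (H2O2, cat. H2SO4, MeOH) to 2,3,4-trimethoxyphenol F1. Iodination ortho to the hydroxyl (I2, morpholine, CH2Cl2) should then give 6-iodo-2,3,4-trimethoxyphenol F2, and benzylation (BnBr, K2CO3, DMF) gives 2-(benzyloxy)-1-iodo-3,4,5-trimethoxybenzene F3. Ullmann coupling of F3 with 7 (CuI, picolinic acid, K3PO4, DMSO, 100 °C) should give 2-(benzyloxy)-1-[2,6-dimethoxy-4-(2,4,6-trimethoxyphenoxy)phenoxy]-3,4,5-trimethoxybenzene F4, and hydrogenolysis (H2, Pd/C, EtOAc) returns 21. This coupling joins two hindered partners and is expected to need forcing conditions.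

2. Step 15. The phenoxide of 21 carries two ortho substituents, one of them the bulky ring B ether, and may couple on divalent copper so slowly that boronic acid 31 is lost to protodeboronation, to oxidation to its phenol and to homocoupling. The fallback changes reaction type and partner: a non-oxidative Ullmann coupling catalysed by monovalent copper. It sets out from 21 and aryl bromide 28 (already on the route, so step 14 falls away) and comes back at 32, with CuI, picolinic acid, K3PO4, DMSO, 100–110 °C under argon. It makes no new compound (F0).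

3. Step 7. The crowded lithium alkoxide 15 may be silylated only in part at low temperature, or may ring-open or lose methoxide when warmed to drive the silylation. The fallback separates the two events; it sets out from 15 and comes back at 16. The alkoxide would be protonated at −78 °C with aqueous NH4Cl and the neutral carbinol, racemic 4-hydroxy-2,3-dimethoxy-4-{1-[2,6-dimethoxy-4-(2,4,6-trimethoxyphenoxy)phenoxy]ethenyl}cyclobut-2-en-1-one F5, isolated. It would then be silylated as the free tertiary alcohol with TBSOTf and 2,6-lutidine in CH2Cl2 (−78 to 0 °C), where longer reaction times are possible without the fragile alkoxide.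

**Further compounds**

F1 | step 8 | 2,3,4-trimethoxyphenol | COc1ccc(O)c(OC)c1OC
F2 | step 8 | 6-iodo-2,3,4-trimethoxyphenol | COc1cc(I)c(O)c(OC)c1OC
F3 | step 8 | 2-(benzyloxy)-1-iodo-3,4,5-trimethoxybenzene | COc1cc(I)c(OCc2ccccc2)c(OC)c1OC
F4 | step 8 | 2-(benzyloxy)-1-[2,6-dimethoxy-4-(2,4,6-trimethoxyphenoxy)phenoxy]-3,4,5-trimethoxybenzene | COc1cc(Oc2c(OC)cc(Oc3c(OC)cc(OC)cc3OC)cc2OC)c(OCc2ccccc2)c(OC)c1OC
F0 | step 15 | none | none
F5 | step 7 | racemic 4-hydroxy-2,3-dimethoxy-4-{1-[2,6-dimethoxy-4-(2,4,6-trimethoxyphenoxy)phenoxy]ethenyl}cyclobut-2-en-1-one | COC1=C(OC)C(O)(C(=C)Oc2c(OC)cc(Oc3c(OC)cc(OC)cc3OC)cc2OC)C1=O
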